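The 6 questions reduce to one: how much of the manner of addition still shows in X at 25 h.

| flask | E | L | Q | remark | time |
|---|---|---|---|---|---|
| midnight | 20 mM | 0.90 equiv | 1 equiv | run made earlier |  |
| spring | 20 mM | 0.45 equiv | 1 equiv | run made earlier |  |
| dusk | 20 mM | 0.68 equiv | 1 equiv | run made earlier |  |
| noon | 40 mM | 0.90 equiv | 1 equiv | run made earlier |  |
| north | 20 mM | 0.900 equiv | 1.00 equiv (fed, over 1.0 h) | all else is in the flask from the start; the feed brings no volume worth counting | 25 h |
| south-west | 20 mM | 0.900 equiv (fed, over 10 h) | 1.00 equiv | all else is in the flask from the start; the feed brings no volume worth counting | 25 h |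
| north-east | 20 mM | 0.900 equiv | 1.00 equiv (in portions, 5, over 10 h) | first portion at the start, last at 10 h | 25 h |
| north-west | 20 mM | 0.900 equiv | 1.00 equiv | everything together at the start | 25 h |
| south-east | 20 mM | 0.900 equiv | 1.00 equiv (fed, over 10 h) | all else is in the flask from the start; the feed brings no volume worth counting | 25 h |

| run | time / h | X / % |
|---|---|---|
| midnight | 5.00 | 29 |
| midnight | 10.0 | 26 |
| midnight | 15.0 | 22 |
| midnight | 20.0 | 23 |
| midnight | 25.0 | 26 |
| spring | 1.50 | 16 |
| spring | 3.00 | 10 |
| spring | 6.00 | 14 |
| spring | 10.0 | 13 |
| spring | 20.0 | 10 |
| dusk | 2.00 | 21 |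
| dusk | 5.00 | 19 |
| dusk | 10.0 | 16 |
| dusk | 15.0 | 16 |
| dusk | 20.0 | 17 |
| noon | 4.00 | 32 |
| noon | 8.00 | 31 |
| noon | 12.0 | 29 |
| noon | 15.0 | 31 |
| noon | 20.0 | 30 |

(scatter of a reading: 2 percentage points)

- the flask that comes out highest in amount of X, in percent of the E charged, or "all alike" when all lie within 1.5 percentage points (north / south-west / north-east / north-west / south-east / all alike)
- X at the end, in percent of the E charged, north
- X at the end, in percent of the E charged, south-west
- X at the end, in percent of the E charged, north-east
- X at the end, in percent of the E charged, north-west
- X at the end, in percent of the E charged, south-east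



The midnight run holds the charges of the 5 flasks, and its last readings average 23.7%. A second way scales other runs by their L charge. The last readings of spring give 24.7%, and those of dusk average 16.3%, which scales to 21.6%. The two ways differ by at most 2 percentage points, about the scatter of 2 points of a single reading.

Early readings part from this. Midnight shows 29% at 5.00 h, and spring, scaled, shows 32.0% at 1.50 h. The early figure cheats: [X] in midnight drops by 7 points at fixed charges, so it is a passing height. The excess over the plateau in midnight reads 5.3 points at 5.00 h and 2.3 points at 10.0 h.

As a reading with its scatter, that gives 6.05 h for the memory time, the time in which the excess of [X] over its plateau shrinks by the factor 2.72, commonly the relaxation time. Dusk, a different run, reads 5.36 h.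

The addition is then a correction to the plateau. The latest addition ends at 10 h, which leaves 15.0 h, and the surviving fraction of an excess is reckoned at 0.0837. An excess of the size read in spring, 8.3 points, is reckoned down to 0.7 points, less than the margin of 1.5 points. This reckoning therefore commits to about 23.7% in each flask, all alike.

The forecast differs: it named south-east highest at 33%, with north 30%, south-west 25%, north-east 31% and north-west 25%, on the picture of “L gone before much Q arrives”.

The flasks come out all alike: north 23.9%, south-west 23.9%, north-east 23.9%, north-west 23.9%, south-east 23.9%.

    E ⇌ G (K = 1.30, k = 0.260 h⁻¹)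
    E + L ⇌ X (K = 150 M⁻¹, k = 280 M⁻¹ h⁻¹)
    Q + L ⇌ J (K = 150 M⁻¹, k = 1700 M⁻¹ h⁻¹)

In north-west, the loss of E to G has a forward half-life of 2.7 h, longer than the 0.14 h for the making of X from E and L. That 2.7 h is still far shorter than the 15.0 h following the end of the south-west feed, a span of 2.48 memory times as read from midnight. At the end of that feed, south-west stands 1.5 points below its final X, which it reaches at 23.9%. North, 13 points above its final X at 1.00 h, has 3.97 such memory times behind it at 25 h and ends at 23.9%.

The runs are calculated for an exercise, noise included.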